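51.3 mM of free reagent is the number I carry through this flask. It is the break-even reagent, R*: the free reagent at which product and starting material stand equal once the reversible steps have come level.

starting material 0.050 M (fed, over 4.0 min); reagent 0.0525 M; capture agent 2.50 mM; time 2.0 d

    capture agent + intermediate A → trapped intermediate (k1 = 0.0251 /M/s)
    reagent + intermediate A ⇌ product (K2 = 22 /M, k2 = 9.04 × 10⁻⁴ /M/s)
    starting material ⇌ intermediate B (K3 = 0.89, k3 = 1.53 × 10⁻⁴ /s)
    starting material + reagent ⇌ intermediate A (K4 = 17.3 /M, k4 = 0.00883 /M/s)

- at 2.0 d, what has stopped the reaction, if anything has (it is still moving / all of the starting material has reacted / the reagent has run out first / forward and back rates have come level)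
- share of the starting material used up at 2.0 d
- product at 2.0 d, in percent of the starting material charged
- intermediate B at 2.0 d, in percent of the starting material charged

- what has gone from starting material into another species counts as reacted, even if it can come back
- the reaction counts as stopped when no species that holds the starting material changes by six tenths of a point or more over the second half of the time
- run time (flask): 2.0 d

The charges allow 52.5% of product. The half-life of intermediate A going to product, forward step alone, is 0.17 d, longer than that of any other step. Even so, it is shorter than 2.0 d. Yet I reckon far less product than that allowance.

With time this ample I expect thermodynamic control, so I ask for the end state. At rest, intermediate B is 0.89 times the starting material. Intermediate A is 17.3 /M times free reagent r times the starting material, and product is 22 /M times r times intermediate A. Product over starting material is therefore r/R* squared.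

Capture has no way back, and its half-life on intermediate A is 0.13 d, shorter than 2.0 d. So I take 2.50 mM off both charges, leaving 0.0475 M of starting-material units and 0.0500 M of reagent. That reagent is below R*, which clears the puzzle: at rest in this flask, even r at 0.0500 M leaves product under starting material, and bound reagent takes r lower still.

Each intermediate A holds one reagent and each product two. I begin with r at 0.0500 M, which gives 0.0128 M of starting material, and the bound reagent brings r to 0.0292 M. A second round gives 0.0175 M and r = 0.0296 M, where I stop, with 0.0174 M of starting material.

| Form | My reckoning, share of the charge |
|---|---|
| starting material | 34.7% |
| intermediate B | 30.9% |
| intermediate A | 17.8% |
| product | 11.6% |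

The forecast says forward and back rates have come level, with 65.2% used, 11.6% product and 30.9% intermediate B, and its grounds include this: “Capture is irreversible”.

The simulation gives forward and back rates have come level, with 65.3% used, 11.6% product and 30.9% intermediate B.

In this flask 56% of the reagent is left at 2.00 d, so r is 0.0296 M. Then r/R* squared is 0.333, and product over starting material reads 0.333. The neighbouring flask with 0.21 M of reagent ends with 66% of that charge left, so r is 0.138 M, above R*. There r/R* squared is 7.24, and product over starting material reads 7.28, with product at 59.7% and starting material at 8.2%.

The rate constants are made up, and the outcome is calculated.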